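**Retrosynthetic overview**
- The target comes from catalyst-controlled C-protonation and hydrolysis of a 3-chloro-4-ethoxy-2-alkylidenecyclopent-3-enone. This sets the C–Cl stereocentre.
- That cyclopentenone comes from a four-to-five ring expansion of an alkynylcyclobutenol: the chlorovinyl ring carbon shifts 1,2 onto the alkyne carbon. This one step builds the C5 ring and fixes the exocyclic alkene geometry.
- The alkynylcyclobutenol comes from the decalin acetylide and 2-chloro-3-ethoxycyclobutenone.
- The ethynyl decalinol comes from a bicyclic β-keto ester (α-face methyl addition sets the carbinol; ester to alkyne). The keto ester comes from an asymmetric proton-initiated bicyclisation of an acyclic (E)-dienyl β-keto ester.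
- The chain comes from a C6 bromide, acetylide, Me3Al, methyl vinyl ketone and dimethyl carbonate. Ring order: A and B together, then the four-membered ring is attached, then it is expanded to the five-membered ring.

Assumption: 3-ethoxycyclobut-2-en-1-one and 5-bromo-2-methylpent-2-ene are taken as catalogue chemicals, and the enol drawn in the target is treated as the resting tautomer of the 1,3-dione.

**Step 1**
Reactants: 1 5-bromo-2-methylpent-2-ene; 2 lithium acetylide–ethylenediamine complex
Product: 3 6-methylhept-5-en-1-yne
Conditions: DMSO, 0 °C to rt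
Reagents that add atoms: none
Why: SN2 alkylation of lithium acetylide with an unhindered primary bromide; no stereocentre is formed.

**Step 2**
Reactants: 3 6-methylhept-5-en-1-yne; 4 but-3-en-2-one (methyl vinyl ketone)
Product: 6 (5E)-6,10-dimethylundeca-5,9-dien-2-one, via alkenyldimethylalane 5 (not isolated)
Conditions: Me3Al (1.5 equiv), Cp2ZrCl2 (20 mol %), CH2Cl2, 0 °C to rt; volatiles off; CuTC (10 mol %), 4, THF, −30 °C; H2O
Reagents that add atoms: trimethylaluminium, C[Al](C)C
Why: Negishi Zr-catalysed syn-carboalumination places Me and Al cis and so fixes the (E)-trisubstituted alkene, and Cu-catalysed conjugate addition of the alkenylalane to the enone transfers it with retention.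

**Step 3**
Reactants: 6 (5E)-6,10-dimethylundeca-5,9-dien-2-one; 7 dimethyl carbonate
Product: 8 methyl (6E)-7,11-dimethyl-3-oxododeca-6,10-dienoate
Conditions: NaH, THF, reflux; 1 M HCl quench
Reagents that add atoms: none
Why: Claisen-type carbomethoxylation under equilibrating conditions goes to the methyl terminus, because only that product is drained as its stabilised enolate; the alkenes are untouched.

**Step 4**
Reactants: 8 methyl (6E)-7,11-dimethyl-3-oxododeca-6,10-dienoate
Product: 9 methyl (1R,4aS,8aS)-5,5,8a-trimethyl-2-oxodecahydronaphthalene-1-carboxylate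
Conditions: confined chiral IDPi Brønsted acid (5 mol %, the antipode that gives 9 in the drawn configuration), (CF3)3COH/CH2Cl2, −10 °C; recrystallise
Reagents that add atoms: none
Why: Proposed new method: the confined strong chiral acid protonates only the terminal trisubstituted alkene and holds the (E)-diene in a chair–chair fold, so anti additions (Stork–Eschenmoser) give the trans-decalin with C4a and C8a set by the catalyst, the enol carbon of the β-keto ester ends the cascade (any O-trapped enol ether re-ionises under the acid and drains to the C-alkylated ketone) and C1 equilibrates to the equatorial ester; the closest known reaction types are the IDPi-catalysed asymmetric cyclisation of homofarnesol to ambrox and the racemic SnCl4 cyclisation of this same β-keto ester.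

**Step 5**
Reactants: 9 methyl (1R,4aS,8aS)-5,5,8a-trimethyl-2-oxodecahydronaphthalene-1-carboxylate
Product: 10 methyl (1R,2S,4aS,8aS)-2-hydroxy-2,5,5,8a-tetramethyldecahydronaphthalene-1-carboxylate
Conditions: MeLi, anhydrous CeCl3 (3 equiv each), THF, −78 °C; cold 0.5 M HCl
Reagents that add atoms: methyllithium, [Li]C
Why: Organocerium 1,2-addition (CeCl3-mediated addition to enolisable 1,3-dicarbonyls) outruns enolisation, and because the axial angular methyl blocks the β face, methyl enters equatorially from the α face and leaves the axial β-OH.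

**Step 6**
Reactants: 10 methyl (1R,2S,4aS,8aS)-2-hydroxy-2,5,5,8a-tetramethyldecahydronaphthalene-1-carboxylate
Product: 12 (1R,2S,4aS,8aS)-1-ethynyl-2,5,5,8a-tetramethyldecahydronaphthalen-2-ol, via hydroxy aldehyde 11 (not isolated)
Conditions: DIBAL-H (2.3 equiv), CH2Cl2, −78 °C; then MeOH, K2CO3, dimethyl (1-diazo-2-oxopropyl)phosphonate, −78 °C to rt; aqueous work-up
Reagents that add atoms: dimethyl (1-diazo-2-oxopropyl)phosphonate, CC(=O)C(=[N+]=[N-])P(=O)(OC)OC
Why: One-pot partial ester reduction and Ohira–Bestmann (Seyferth–Gilbert) homologation; the neighbouring aluminium alkoxide stabilises the hemiacetal, and the side chain is already equatorial, so C1 is not scrambled.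

**Step 7**
Reactants: 13 3-ethoxycyclobut-2-en-1-one
Product: 14 2-chloro-3-ethoxycyclobut-2-en-1-one
Conditions: NCS (1.05 equiv), CH2Cl2, 0 °C to rt
Reagents that add atoms: N-chlorosuccinimide, O=C1CCC(=O)N1Cl
Why: Electrophilic α-chlorination of a vinylogous ester at its only nucleophilic carbon (C2), followed by proton loss.

**Step 8**
Reactants: 12 (1R,2S,4aS,8aS)-1-ethynyl-2,5,5,8a-tetramethyldecahydronaphthalen-2-ol; 14 2-chloro-3-ethoxycyclobut-2-en-1-one
Product: 16 2-chloro-3-ethoxy-1-{[(1S,2S,4aS,8aS)-2-hydroxy-2,5,5,8a-tetramethyldecahydronaphthalen-1-yl]ethynyl}cyclobut-2-en-1-ol (both C-1 epimers), via dilithiated alkynol 15 (not isolated)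
Conditions: n-BuLi (2.1 equiv), THF, −78 °C; 14, −78 °C; H2O quench; Et3N-washed silica
Reagents that add atoms: none
Why: 1,2-Addition of a lithium acetylide to the strained cyclobutenone carbonyl (enolisation would give an antiaromatic dienolate); the new carbinol centre forms as a mixture and is erased in step 9.

**Step 9**
Reactants: 16 2-chloro-3-ethoxy-1-{[(1S,2S,4aS,8aS)-2-hydroxy-2,5,5,8a-tetramethyldecahydronaphthalen-1-yl]ethynyl}cyclobut-2-en-1-ol
Product: 17 (2E)-3-chloro-4-ethoxy-2-{[(1R,2S,4aS,8aS)-2-hydroxy-2,5,5,8a-tetramethyldecahydronaphthalen-1-yl]methylidene}cyclopent-3-en-1-one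
Conditions: Pd2(dba)3·CHCl3 (2.5 mol %), DPEphos (6 mol %), PhCO2H (10 mol %), toluene, 35 °C, no amine base
Reagents that add atoms: none
Why: Proposed new method: Pd(0)/PhCO2H gives H–Pd–O2CPh, which adds syn across the alkyne with H on the carbon next to the very hindered decalin C-1 and Pd next to the carbinol; carboxylate/alkoxide exchange, strain-releasing β-carbon elimination of the carbinol–C(sp2) ring bond (the donor-substituted chlorovinyl carbon moves in preference to CH2) and fast C(sp2)–C(sp2) reductive elimination amount to a 1,2-shift with retention at the alkenyl carbon, so the migrated carbon ends cis to H and the decalin cis to C=O (also the less strained isomer, since the in-plane Cl avoids the decalin); the closest known reaction types are the Pd–H-triggered Wagner–Meerwein ring expansion of allenylcyclobutanols and the carbopalladative ring expansion of 1-alkynylcyclobutanols, whereas π-acid variants add anti and give the opposite geometry.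

**Step 10**
Reactants: 17 (2E)-3-chloro-4-ethoxy-2-{[(1R,2S,4aS,8aS)-2-hydroxy-2,5,5,8a-tetramethyldecahydronaphthalen-1-yl]methylidene}cyclopent-3-en-1-one
Product: 18 (4E,5R)-5-chloro-3-hydroxy-4-{[(1R,2S,4aS,8aS)-2-hydroxy-2,5,5,8a-tetramethyldecahydronaphthalen-1-yl]methylidene}cyclopent-2-en-1-one
Conditions: chiral BINOL-derived N-triflyl phosphoramide (5 mol %), H2O (3 equiv), toluene, −40 °C
Reagents that add atoms: water, O
Why: Chiral-Brønsted-acid-catalysed enantioselective protonation of an enol ether: rate-limiting C-protonation of the chloro enol ether inside the chiral ion pair sets the C–Cl centre (it is too far from the decalin for substrate bias, so the catalyst antipode giving 5R is picked in a two-run screen), water then adds to the oxocarbenium ion, ethanol leaves, and the 1,3-dione enolises, which lowers the acidity of the new C–H and guards it against epimerisation while the alkene geometry is kept.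

**Compound list**
1 | 5-bromo-2-methylpent-2-ene | CC(C)=CCCBr | starting material
2 | lithium acetylide–ethylenediamine complex | [Li]C#C.NCCN | starting material
3 | 6-methylhept-5-en-1-yne | C#CCCC=C(C)C | intermediate
4 | but-3-en-2-one | CC(=O)C=C | starting material
5 | [(1E)-2,6-dimethylhepta-1,5-dien-1-yl]dimethylalane | C[Al](C)/C=C(\C)CCC=C(C)C | intermediate
6 | (5E)-6,10-dimethylundeca-5,9-dien-2-one | CC(=O)CC/C=C(\C)CCC=C(C)C | intermediate
7 | dimethyl carbonate | COC(=O)OC | starting material
8 | methyl (6E)-7,11-dimethyl-3-oxododeca-6,10-dienoate | COC(=O)CC(=O)CC/C=C(\C)CCC=C(C)C | intermediate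
9 | methyl (1R,4aS,8aS)-5,5,8a-trimethyl-2-oxodecahydronaphthalene-1-carboxylate (trans-decalin; equatorial ester) | CC1(C)CCC[C@]2(C)[C@@H](C(=O)OC)C(=O)CC[C@@H]12 | intermediate
10 | methyl (1R,2S,4aS,8aS)-2-hydroxy-2,5,5,8a-tetramethyldecahydronaphthalene-1-carboxylate (axial OH, cis to ester and angular methyl) | CC1(C)CCC[C@]2(C)[C@@H](C(=O)OC)[C@@](C)(O)CC[C@@H]12 | intermediate
11 | (1R,2S,4aS,8aS)-2-hydroxy-2,5,5,8a-tetramethyldecahydronaphthalene-1-carbaldehyde | CC1(C)CCC[C@]2(C)[C@@H](C=O)[C@@](C)(O)CC[C@@H]12 | intermediate
12 | (1R,2S,4aS,8aS)-1-ethynyl-2,5,5,8a-tetramethyldecahydronaphthalen-2-ol | CC1(C)CCC[C@]2(C)[C@@H](C#C)[C@@](C)(O)CC[C@@H]12 | intermediate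
13 | 3-ethoxycyclobut-2-en-1-one | CCOC1=CC(=O)C1 | starting material
14 | 2-chloro-3-ethoxycyclobut-2-en-1-one | CCOC1=C(Cl)C(=O)C1 | intermediate
15 | dilithium salt of 12 (C-lithio acetylide, O-lithio alkoxide) | CC1(C)CCC[C@]2(C)[C@@H](C#C[Li])[C@@](C)(O[Li])CC[C@@H]12 | intermediate
16 | 2-chloro-3-ethoxy-1-{[(1S,2S,4aS,8aS)-2-hydroxy-2,5,5,8a-tetramethyldecahydronaphthalen-1-yl]ethynyl}cyclobut-2-en-1-ol (same decalin as 12, the C-1 descriptor changes only by CIP priority; both carbinol epimers) | CC1(C)CCC[C@]2(C)[C@@H](C#CC3(O)CC(OCC)=C3Cl)[C@@](C)(O)CC[C@@H]12 | intermediate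
17 | (2E)-3-chloro-4-ethoxy-2-{[(1R,2S,4aS,8aS)-2-hydroxy-2,5,5,8a-tetramethyldecahydronaphthalen-1-yl]methylidene}cyclopent-3-en-1-one (decalin cis to C=O) | CC1(C)CCC[C@]2(C)[C@@H](/C=C3\C(=O)CC(OCC)=C3Cl)[C@@](C)(O)CC[C@@H]12 | intermediate
18 | (4E,5R)-5-chloro-3-hydroxy-4-{[(1R,2S,4aS,8aS)-2-hydroxy-2,5,5,8a-tetramethyldecahydronaphthalen-1-yl]methylidene}cyclopent-2-en-1-one | CC1(C)CCC[C@]2(C)[C@@H](/C=C3\C(O)=CC(=O)[C@@H]3Cl)[C@@](C)(O)CC[C@@H]12 | target

**Step count**
Total step count: 10. Longest linear sequence: 9 (steps 1–6, 8, 9, 10); step 7 is a one-step side branch.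

**Three steps most likely to fail**

Step 4 (new asymmetric bicyclisation). The risks are persistent O-trapping by the ketone, catalyst inhibition by the dicarbonyl, and modest ee. The fallback sets out from 8. SnCl4 in wet CH2Cl2 at 0 °C, the established Lewis-acid cyclisation of this β-keto ester, gives the racemate, that is 9 together with the mirror-image (1S,4aR,8aR) keto ester F1. Preparative chiral SFC removes F1, and the route is rejoined at 9. This replaces asymmetric catalysis by racemic synthesis plus resolution.

Step 9 (new hydropalladative ring expansion). The risks are the wrong hydropalladation regiochemistry (chelation by the decalin OH), acid ionisation of the cyclobutenol to the 3-alkynylcyclobutenone, and six-ring closure to a phenol. The fallback sets out from 16. The known gold(I)-catalysed ring expansion of 1-alkynylcyclobutanols ([(4-CF3C6H4)3P]AuCl/AgSbF6, 2 mol %, CH2Cl2, rt) proceeds by anti addition and gives the strained (2Z) dienone F2. Iodine (5 mol %) under visible light then equilibrates F2 to the less strained isomer, rejoining at 17.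

Step 10 (catalyst-controlled protonation). The risks are low facial selectivity on this chloro dienol ether, premature tautomerisation of 17 to the conjugated vinylogous ester, and epimerisation of the product. The fallback sets out from 17. Achiral hydrolysis (oxalic acid, wet THF, 0 °C) gives 18 and the (5S) epimer F3 in about 1:1 ratio. Preparative HPLC separates them. F3 is re-equilibrated with catalytic Et3N in MeCN and recycled, so the material converges on 18.

**Further compounds**
F1 | step 4 | methyl (1S,4aR,8aR)-5,5,8a-trimethyl-2-oxodecahydronaphthalene-1-carboxylate | CC1(C)CCC[C@@]2(C)[C@H](C(=O)OC)C(=O)CC[C@H]12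
F2 | step 9 | (2Z)-3-chloro-4-ethoxy-2-{[(1R,2S,4aS,8aS)-2-hydroxy-2,5,5,8a-tetramethyldecahydronaphthalen-1-yl]methylidene}cyclopent-3-en-1-one | CC1(C)CCC[C@]2(C)[C@@H](/C=C3/C(=O)CC(OCC)=C3Cl)[C@@](C)(O)CC[C@@H]12
F3 | step 10 | (4E,5S)-5-chloro-3-hydroxy-4-{[(1R,2S,4aS,8aS)-2-hydroxy-2,5,5,8a-tetramethyldecahydronaphthalen-1-yl]methylidene}cyclopent-2-en-1-one | CC1(C)CCC[C@]2(C)[C@@H](/C=C3\C(O)=CC(=O)[C@H]3Cl)[C@@](C)(O)CC[C@@H]12
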